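All constants stand for no real mixture, and the outcome is calculated.

The choice here is to follow the substrate's clock rather than every species, and to ask of each recipe how many turnovers it grants.

    reagent in the reaction phase → decomposed reagent (k1 = 1.2 × 10⁻⁴ min⁻¹)
    reagent in the reaction phase ⇌ reagent in the second phase, rate k2*([reagent in the reaction phase] - [reagent in the second phase]/K2) per volume of the first phase (K2 = 1.0, k2 = 9.7 × 10⁻⁴ min⁻¹)
    reagent in the reaction phase + target → over-reacted product (k3 = 0.0024 M⁻¹ min⁻¹)
    2 reagent in the reaction phase → self-condensation product (k4 = 0.0016 M⁻¹ min⁻¹)
    substrate + reagent in the reaction phase → target (k5 = 0.0013 M⁻¹ min⁻¹)

substrate 1.0 M; reagent in the second phase 1.10 equiv; time 25 h; volume of the second phase over the first 2.0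

- east: doubling the amount of reagent in the second phase, all else as stated
- west: doubling the transfer coefficient of step 2, all else as stated

- target at 25 h, in percent of the substrate charged
- the change that raises the amount of target at 25 h, in percent of the substrate charged most ("none" if none brings more than 2 percentage points) (east / west / none)
- amount of target at 25 h, in percent of the substrate charged, after east

- a step written with two of one species runs at k times the square of its concentration and takes two of it each time
- in the second phase: reagent in the second phase; everything else is in the first
- charges count per volume of the first phase; a concentration in a rate is the amount of a species over the volume of its own phase; every rate counts per litre of the first phase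
- run time (flask): 25 h

The reagent in the second phase starts at 0.550 M, and a one-way drain at the transfer coefficient over the volume ratio is reckoned to bring it to 0.382 M at mid-run. Balancing that inflow against the return, decomposition, the full substrate and self-condensation puts [reagent in the reaction phase] at 0.132 M, reached after a lag of 309 min, the reciprocal of those loss frequencies with self-condensation taken at its slope. Substrate is pseudo-first-order at that level, and over the remaining time the count comes to 0.204: this is the turnover count, the time integral of the substrate's rate constant times [reagent in the reaction phase]. It leaves 81.5 % of the substrate, and since target is attacked on the same clock with a larger constant, this reckoning gives 15.3 % of target.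

A second way counts reagent instead. One-way crossing by the end totals 0.569 M, and 70.6 % of what reacts at that level meets substrate, which makes 0.402 M against the count's 0.185 M, twice as much. The budget is the one that cheats, because the return at the balance level is a third of the inflow and 0.132 M stays unspent in the reaction phase. Charging both leaves a net crossing of 0.404 M and then 0.192 M turned over, close to the count, though both ways lean on the same level, so this tests the bookkeeping and not the level.

For east the level becomes 0.236 M, the count 0.381 and target 22.3 %. For west the level is 0.136 M and the count 0.223, so this reckoning puts target at 16.3 %, a reckoned gain of 1.00 percentage point and less than east gives.

The forecast, above this reckoning's figure, gave 16.2 % (from 15.2 % to 17.2 %), east as the change and 22.8 % after it (from 21.5 % to 24 %), with the instruction “Treat this as a reagent slowly feeding from the second phase”.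

The flask holds 16.3 % of target, and east brings 22.9 %, a gain of 6.7 points against 3.3 points for west. Substrate in the flask stands at 80.0 % after 25.0 h, a turnover count of 0.223. For the neighbouring flask with 0.25 M of substrate, its equivalents of reagent held, the same balance gives a level of 0.0579 M, a count of 0.0708 and 93.2 % of its substrate left. After 25.0 h that neighbour holds 92.0 % of its substrate and 7.45 % of target.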